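## Retrosynthetic overview
1. A Claisen–Schmidt cut at the chalcone C=C gives 4'-hydroxyacetophenone (ring A, bought) and a dihydrobenzofuran-5-carbaldehyde. The CMe2OH group is traced back to a methyl ester on C2 and the aldehyde to a methyl ester on C5.
2. Enabling feature: in the dihydrofuran ring, C3 is a bare benzylic CH2 on C3a, ortho to O1 on C7a. O1–C7a–C3a–C3 is therefore a masked o-quinone methide, and C2, the only stereocentre, is the single ring atom missing.
3. C2 is supplied as the carbon of an ester-stabilised ammonium ylide whose cinchona nitrogen is the leaving group. One [4+1] annulation forms both C3–C2 and O1–C2.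
4. The methide precursor carries a silyl ether at the future O1 and a benzylic NMe3+ at the future C3. It is made from methyl 2,4-dihydroxybenzoate by C3 Mannich reaction, 4-O-silylation, base-free 2-O-methylation, and N-quaternisation last.
5. Ring order: benzene ring B is bought, the dihydrofuran ring closes in step 7, and ring A is attached in step 11.

Key step: step 7

Precedent does not predict the sense of induction of a cinchona leaving group on a methide without a C3 substituent, so the series that gives (S)-14, quinidine or quinine, is used. Either pseudoenantiomeric salt is made by the same steps 5 and 6, and nothing else changes.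

## Route

Step 1
Reactants: 1 methyl 2,4-dihydroxybenzoate; 2 N,N-dimethylmethyleneiminium iodide
Product: 3 methyl 3-[(dimethylamino)methyl]-2,4-dihydroxybenzoate
Conditions: 2 (1.0 equiv), K2CO3 (1.1 equiv), CH2Cl2, 0 °C → rt
Reagents that add atoms: none
Why: Mannich aminomethylation should go to C3 because it is ortho to both hydroxyls and the 2-OH/ester chelate localises enol character in the C3=C4 bond, the same bias that directs Mannich reagents to C3 of resacetophenones and C8 of 7-hydroxycoumarins, while one equivalent of iminium salt limits a second attack at C5.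

Step 2
Reactants: 3 methyl 3-[(dimethylamino)methyl]-2,4-dihydroxybenzoate
Product: 4 methyl 4-[(tert-butyldimethylsilyl)oxy]-3-[(dimethylamino)methyl]-2-hydroxybenzoate
Conditions: TBSCl (1.1 equiv), imidazole (2.2 equiv), CH2Cl2, 0 °C → rt
Reagents that add atoms: tert-butyldimethylsilyl chloride, CC(C)(C)[Si](C)(C)Cl
Why: Imidazole-mediated silyl ether formation should select the more acidic 4-OH, which has one ortho neighbour, over the 2-OH, which is hydrogen-bonded to the ester carbonyl and flanked on both sides.

Step 3
Reactants: 4 methyl 4-[(tert-butyldimethylsilyl)oxy]-3-[(dimethylamino)methyl]-2-hydroxybenzoate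
Product: 5 methyl 4-[(tert-butyldimethylsilyl)oxy]-3-[(dimethylamino)methyl]-2-methoxybenzoate
Conditions: MeOH (3 equiv), PPh3, DIAD, THF, 0 °C → rt
Reagents that add atoms: methanol, CO
Why: In this Mitsunobu etherification the methyl electrophile exists only as the methoxyphosphonium partner of the phenoxide, so the salicylate-type 2-OH is methylated while NMe2 stays tertiary and the aryl silyl ether sees no carbonate, which means a 2-phenoxide never sits next to a benzylic ammonium group and no methide can escape through the wrong oxygen.

Step 4
Reactants: 5 methyl 4-[(tert-butyldimethylsilyl)oxy]-3-[(dimethylamino)methyl]-2-methoxybenzoate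
Product: 6 [6-(tert-butyldimethylsilyloxy)-2-methoxy-3-(methoxycarbonyl)benzyl]trimethylammonium iodide
Conditions: MeI (5 equiv), MeCN, rt, dark; precipitation with Et2O
Reagents that add atoms: iodomethane, CI
Why: The Menshutkin quaternisation runs without base or fluoride, so the amine is the only nucleophile present and the silyl ether and ester are untouched.

Step 5
Reactants: 7 quinidine or quinine
Product: 8 9-O-methylquinidine or 9-O-methylquinine
Conditions: NaH (1.3 equiv), DMF, 0 °C → rt; MeI (1.05 equiv), 0 °C
Reagents that add atoms: iodomethane, CI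
Why: Williamson etherification of the preformed C9 alkoxide outruns N-methylation, and the cap is needed because a free C9–OH would lactonise onto the N-CH2CO2Me arm of the later salt (six-membered ring) or add to the methide.

Step 6
Reactants: 8 9-O-methylquinidine or 9-O-methylquinine; 9 methyl bromoacetate
Product: 10 N-(2-methoxy-2-oxoethyl)-9-O-methylquinidinium or -quininium bromide (alkylated on the quinuclidine nitrogen)
Conditions: 8 (1.05 equiv), 9 (1.0 equiv), THF, rt; trituration with Et2O
Reagents that add atoms: none
Why: The Menshutkin reaction takes place at the sp3 quinuclidine nitrogen, which is far more nucleophilic than the quinoline nitrogen, and the slight excess of amine plus trituration leaves no free bromoacetate for trimethylamine to convert into an achiral ylide in step 7.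

Step 7
Reactants: 6 [6-(tert-butyldimethylsilyloxy)-2-methoxy-3-(methoxycarbonyl)benzyl]trimethylammonium iodide; 10 N-(2-methoxy-2-oxoethyl)-9-O-methylquinidinium or -quininium bromide, with the pseudoenantiomer chosen for (S)-14
Product: 14 dimethyl (S)-4-methoxy-2,3-dihydrobenzofuran-2,5-dicarboxylate, via o-quinone methide 11 (not isolated), via ammonium ylide 12 (not isolated), via phenoxide betaine 13 (not isolated)
Conditions: 10 (1.5 equiv), Cs2CO3 (2 equiv), CsF (2 equiv), 4 Å MS, MeCN, 0 °C → rt, slow Ar sweep; 6 added in portions
Reagents that add atoms: none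
Why: Proposed new method: fluoride removes the silyl group of 6 and the phenoxide expels trimethylamine by 1,4-elimination to give methide 11, while carbonate deprotonates 10 to the ester-stabilised ylide 12, whose carbon adds to the exocyclic CH2 of 11 with rearomatisation (C3–C2 bond) to give betaine 13. The phenoxide oxygen of 13 then attacks C2 from the side opposite the quinuclidinium nitrogen in a 5-exo-tet SN2 closure with inversion (O1–C2 bond), which forms the dihydrofuran ring and returns amine 8. The closest known reactions are the enantioselective [4+1] annulation of aryl-substituted o-quinone methides with cinchona-derived ammonium ylides and the racemic annulation of terminally unsubstituted methides with sulfonium or pyridinium ylides, and the new element is that C2 is the only stereocentre, so no C3 substituent relays the induction. C2 is controlled by the chiral quinuclidinium bound directly to it: the C2–H of 13 lies between N+ and the ester and can be exchanged by carbonate, so the betaine epimers should interconvert, and with the chosen alkaloid the (R)-epimer, expected to have the less hindered backside trajectory past the quinoline and C9-methoxy groups, should close faster to (S)-14 (Curtin–Hammett, dynamic kinetic resolution). Methide 11 must be captured by 12 rather than by trimethylamine, water or a second methide, and this is secured by the electron-poor ester-bearing methide, excess ylide, portionwise addition of 6, molecular sieves and the argon sweep that carries off trimethylamine. The step also needs the absence of any achiral ylide and no epimerisation of the α-aryloxy ester, which the bromoacetate-free salt 10 and solid carbonate at or below room temperature provide.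

Step 8
Reactants: 14 dimethyl (S)-4-methoxy-2,3-dihydrobenzofuran-2,5-dicarboxylate
Product: 16 methyl (S)-2-(2-hydroxypropan-2-yl)-4-methoxy-2,3-dihydrobenzofuran-5-carboxylate, via methyl ketone 15 (not isolated)
Conditions: MeMgBr (2.2 equiv), THF, −78 → −40 °C; sat. aq NH4Cl
Reagents that add atoms: methylmagnesium bromide, C[Mg]Br
Why: The double Grignard addition should select the aliphatic ester, which is inductively activated by O1 and can chelate magnesium, over the aromatic ester, which is deactivated by the para O1 and ortho OMe donors, while ketone 15 is more reactive than either ester and low temperature suppresses enolisation at C2.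

Step 9
Reactants: 16 methyl (S)-2-(2-hydroxypropan-2-yl)-4-methoxy-2,3-dihydrobenzofuran-5-carboxylate
Product: 17 (S)-2-[5-(hydroxymethyl)-4-methoxy-2,3-dihydrobenzofuran-2-yl]propan-2-ol
Conditions: LiAlH4 (2 equiv), THF, 0 °C → rt; neutral aqueous work-up
Reagents that add atoms: none
Why: Hydride reduction of the remaining ester gives the benzylic alcohol, the tertiary alcohol only consumes one hydride as its alkoxide, and a non-acidic work-up protects the electron-rich benzylic alcohol from ionisation.

Step 10
Reactants: 17 (S)-2-[5-(hydroxymethyl)-4-methoxy-2,3-dihydrobenzofuran-2-yl]propan-2-ol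
Product: 18 (S)-2-(2-hydroxypropan-2-yl)-4-methoxy-2,3-dihydrobenzofuran-5-carbaldehyde
Conditions: activated MnO2 (excess), CH2Cl2, rt
Reagents that add atoms: none
Why: MnO2 oxidation is selective for the benzylic alcohol and stops at the aldehyde, and the tertiary alcohol cannot be oxidised.

Step 11
Reactants: 18 (S)-2-(2-hydroxypropan-2-yl)-4-methoxy-2,3-dihydrobenzofuran-5-carbaldehyde; 19 4'-hydroxyacetophenone
Product: 21 (E)-1-(4-hydroxyphenyl)-3-[(2S)-2-(2-hydroxypropan-2-yl)-4-methoxy-2,3-dihydro-1-benzofuran-5-yl]prop-2-en-1-one, via aldol adduct 20 (not isolated)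
Conditions: 19 (1.2 equiv), KOH (50% aq, excess), EtOH, rt; then cold 1 M HCl to pH 5–6
Reagents that add atoms: none
Why: In the Claisen–Schmidt condensation, excess hydroxide forms the phenoxide enolate of 19, aldol 20 loses water by E1cB to give the thermodynamically preferred (E)-enone, and C2 no longer carries an acidifying group and cannot epimerise.

## Compound list
1 | methyl 2,4-dihydroxybenzoate | COC(=O)c1ccc(O)cc1O | starting material
2 | N,N-dimethylmethyleneiminium iodide | C=[N+](C)C.[I-] | starting material
3 | methyl 3-[(dimethylamino)methyl]-2,4-dihydroxybenzoate | COC(=O)c1ccc(O)c(CN(C)C)c1O | intermediate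
4 | methyl 4-[(tert-butyldimethylsilyl)oxy]-3-[(dimethylamino)methyl]-2-hydroxybenzoate | COC(=O)c1ccc(O[Si](C)(C)C(C)(C)C)c(CN(C)C)c1O | intermediate
5 | methyl 4-[(tert-butyldimethylsilyl)oxy]-3-[(dimethylamino)methyl]-2-methoxybenzoate | COC(=O)c1ccc(O[Si](C)(C)C(C)(C)C)c(CN(C)C)c1OC | intermediate
6 | [6-(tert-butyldimethylsilyloxy)-2-methoxy-3-(methoxycarbonyl)benzyl]trimethylammonium iodide | COC(=O)c1ccc(O[Si](C)(C)C(C)(C)C)c(C[N+](C)(C)C)c1OC.[I-] | intermediate
7 | quinidine or quinine (alkaloid stereocentres left unspecified in the SMILES of 7, 8, 10, 12 and 13) | COC1=CC2=C(C=CN=C2C=C1)C(C3CC4CCN3CC4C=C)O | starting material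
8 | 9-O-methylquinidine or 9-O-methylquinine | COC1=CC2=C(C=CN=C2C=C1)C(C3CC4CCN3CC4C=C)OC | intermediate
9 | methyl bromoacetate | COC(=O)CBr | starting material
10 | N-(2-methoxy-2-oxoethyl)-9-O-methylquinidinium or -quininium bromide | COC1=CC2=C(C=CN=C2C=C1)C(C3CC4CC[N+]3(CC(=O)OC)CC4C=C)OC.[Br-] | intermediate
11 | methyl 2-methoxy-3-methylidene-4-oxocyclohexa-1,5-diene-1-carboxylate (o-quinone methide) | COC(=O)C1=C(OC)C(=C)C(=O)C=C1 | intermediate
12 | 9-O-methylquinidinium or -quininium (methoxycarbonyl)methylide | COC1=CC2=C(C=CN=C2C=C1)C(C3CC4CC[N+]3([CH-]C(=O)OC)CC4C=C)OC | intermediate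
13 | phenoxide betaine, (R) at the carbon that becomes C2 (reactive epimer) | COC1=CC2=C(C=CN=C2C=C1)C(C3CC4CC[N+]3([C@H](Cc5c([O-])ccc(C(=O)OC)c5OC)C(=O)OC)CC4C=C)OC | intermediate
14 | dimethyl (S)-4-methoxy-2,3-dihydrobenzofuran-2,5-dicarboxylate | COC(=O)c1ccc2c(c1OC)C[C@@H](C(=O)OC)O2 | intermediate
15 | methyl (S)-2-acetyl-4-methoxy-2,3-dihydrobenzofuran-5-carboxylate | COC(=O)c1ccc2c(c1OC)C[C@@H](C(C)=O)O2 | intermediate
16 | methyl (S)-2-(2-hydroxypropan-2-yl)-4-methoxy-2,3-dihydrobenzofuran-5-carboxylate | COC(=O)c1ccc2c(c1OC)C[C@@H](C(C)(C)O)O2 | intermediate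
17 | (S)-2-[5-(hydroxymethyl)-4-methoxy-2,3-dihydrobenzofuran-2-yl]propan-2-ol | COc1c(CO)ccc2c1C[C@@H](C(C)(C)O)O2 | intermediate
18 | (S)-2-(2-hydroxypropan-2-yl)-4-methoxy-2,3-dihydrobenzofuran-5-carbaldehyde | COc1c(C=O)ccc2c1C[C@@H](C(C)(C)O)O2 | intermediate
19 | 4'-hydroxyacetophenone | CC(=O)c1ccc(O)cc1 | starting material
20 | 3-hydroxy-1-(4-hydroxyphenyl)-3-[(2S)-2-(2-hydroxypropan-2-yl)-4-methoxy-2,3-dihydrobenzofuran-5-yl]propan-1-one (both carbinol epimers) | COc1c(C(O)CC(=O)c2ccc(O)cc2)ccc2c1C[C@@H](C(C)(C)O)O2 | intermediate
21 | (E)-1-(4-hydroxyphenyl)-3-[(2S)-2-(2-hydroxypropan-2-yl)-4-methoxy-2,3-dihydro-1-benzofuran-5-yl]prop-2-en-1-one | COc1c(/C=C/C(=O)c2ccc(O)cc2)ccc2c1C[C@@H](C(C)(C)O)O2 | target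

## Step count
Total step count: 11.
Longest linear sequence: 9 (steps 1–4 and 7–11). Steps 5 and 6 form a two-step branch.

## Steps most likely to fail

**Step 7.**
- The alkaloid may discriminate poorly between the two betaine epimers in the ring closure.
- The phenoxide is stabilised by its para ester and may expel trimethylamine slowly.
- The methide may be lost to self-condensation, or the new α-aryloxy ester may epimerise under base.

The fallback sets out from 6 and comes back at 14, using known chemistry only. The same fluoride-released methide is trapped with the achiral ylide of commercial (2-methoxy-2-oxoethyl)dimethylsulfonium bromide (CsF, Cs2CO3, MeCN, rt). This is the established racemic [4+1] annulation of unsubstituted methides and gives racemic dimethyl 4-methoxy-2,3-dihydrobenzofuran-2,5-dicarboxylate F1. One equivalent of LiOH (THF–H2O, 0 °C) hydrolyses only the aliphatic ester to the racemic monoacid F2. Fractional crystallisation with (S)-1-phenylethylamine gives the salt of the (S)-acid F3; the antipodal amine is used if the (R)-acid crystallises instead. Dilute acid frees the (S)-monoacid F4, and Fischer esterification (MeOH, cat. H2SO4) returns 14.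

**Step 8.**
- The Grignard reagent may also attack the aromatic ester.
- Enolisation of the transient ketone may erode the configuration at C2.

The fallback sets out from 14 and comes back at 16, and it adds the two methyl groups one at a time. LiOH (1.0 equiv, THF–H2O, 0 °C) cleaves only the aliphatic ester to the (S)-monoacid F4, the same compound as in the first fallback. Coupling with N,O-dimethylhydroxylamine hydrochloride (EDC·HCl, HOBt, N-methylmorpholine, CH2Cl2) gives the Weinreb amide F5. MeMgBr (1.1 equiv, THF, −78 °C) stops at the chelated tetrahedral adduct and gives ketone 15 on quenching, now isolated. One further equivalent of MeMgBr premixed with anhydrous CeCl3 (−78 °C) should add to the ketone much faster than to the aromatic ester and with little enolisation, giving 16.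

**Step 3.**
- The hindered, hydrogen-bonded phenol may fail to engage.
- The methoxyphosphonium ion may methylate the neighbouring dimethylamino group instead.

The fallback sets out from 4 and comes back at 5, and it masks the competing nucleophile so that an ordinary Williamson methylation can be used. BH3·THF (1.0 equiv, THF, 0 °C) converts the amine into the amine–borane of the phenol F6. MeI and K2CO3 in dry acetone (rt → 40 °C) methylate the 2-OH to the amine–borane of the methyl ether F7, with nitrogen unable to quaternise. Borane transfer to DABCO (toluene, 60 °C) then releases 5.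

## Further compounds
F1 | step 7 | dimethyl (±)-4-methoxy-2,3-dihydrobenzofuran-2,5-dicarboxylate | COC(=O)c1ccc2c(c1OC)CC(C(=O)OC)O2
F2 | step 7 | (±)-4-methoxy-5-(methoxycarbonyl)-2,3-dihydrobenzofuran-2-carboxylic acid | COC(=O)c1ccc2c(c1OC)CC(C(=O)O)O2
F3 | step 7 | (S)-1-phenylethylammonium (S)-4-methoxy-5-(methoxycarbonyl)-2,3-dihydrobenzofuran-2-carboxylate | COC(=O)c1ccc2c(c1OC)C[C@@H](C(=O)[O-])O2.C[C@H]([NH3+])c1ccccc1
F4 | step 7 | (S)-4-methoxy-5-(methoxycarbonyl)-2,3-dihydrobenzofuran-2-carboxylic acid | COC(=O)c1ccc2c(c1OC)C[C@@H](C(=O)O)O2
F5 | step 8 | methyl (S)-4-methoxy-2-[methoxy(methyl)carbamoyl]-2,3-dihydrobenzofuran-5-carboxylate | COC(=O)c1ccc2c(c1OC)C[C@@H](C(=O)N(C)OC)O2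
F6 | step 3 | borane complex of methyl 4-[(tert-butyldimethylsilyl)oxy]-3-[(dimethylamino)methyl]-2-hydroxybenzoate | COC(=O)c1ccc(O[Si](C)(C)C(C)(C)C)c(C[N+](C)(C)[BH3-])c1O
F7 | step 3 | borane complex of methyl 4-[(tert-butyldimethylsilyl)oxy]-3-[(dimethylamino)methyl]-2-methoxybenzoate | COC(=O)c1ccc(O[Si](C)(C)C(C)(C)C)c(C[N+](C)(C)[BH3-])c1OC
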